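**Plan**
- Cuts, in retrosynthetic order: the aryl ether C–O bond (oxa-Michael addition of umbelliferone), the C-2 methylidene (methylenation of a C-2 ketone unveiled by a Stork–Danheiser transposition), a C-1 methylidene (Wittig), and, in one operation, both ring A bonds C-8–C-8a and C-4a–C-5.
- Enabling feature: ring A is a cyclohexanol with its oxygen at C-6, 1,4 to the quaternary C-8a and next to the gem-dimethyl C-5. This is the retron of a 2-silyloxy diene (C-8, C-7, C-6, C-5) adding across C-4a–C-8a, a bond flanked in ring B by C-4 and C-1, the carbonyl carbons of 2-methoxy-6-methyl-1,4-benzoquinone.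
- Forward order: ring B is bought as the quinone, ring A is closed on it by a catalytic enantioselective Diels–Alder reaction, ring B is then re-dressed (C-4a epimerisation, C-1 methylenation, oxygen transposition C-4 → C-2), and the coumarin is joined in the last step but one.
- Stereochemistry: C-8a from the chiral Lewis acid made from (S)-BINOL and TiCl2(OiPr)2; C-4a by equilibration to the trans-decalin; C-6 by equatorial hydride delivery (axial alcohol); C-1 by enolate protonation anti to the angular methyl, which is also the equatorial, thermodynamic position.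

Key step: step 2

Remark: locants in all names and in the text follow the octahydronaphthalene numbering of the target, so a given carbon keeps its number in every bicyclic compound (some names therefore do not use lowest locants).
Remark: 4-methylpent-1-en-3-one and 2-methoxy-6-methyl-1,4-benzoquinone are taken as catalogue compounds; each is otherwise one routine oxidation from the commercial allylic alcohol or phenol.

Step 1
Reactants: 1 4-methylpent-1-en-3-one
Product: 2 tert-butyl(dimethyl)[(4-methylpenta-1,3-dien-3-yl)oxy]silane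
Conditions: TBSOTf (1.1 equiv), Et3N (1.5 equiv), Et2O, 0 °C
Reagents that add atoms: tert-butyldimethylsilyl trifluoromethanesulfonate, CC(C)(C)[Si](C)(C)OS(=O)(=O)C(F)(F)F
Why: Soft enolisation and O-silylation (silyl enol ether formation) of an enone whose only enolisable hydrogen is the isopropyl methine should give the 2-silyloxy diene as a single isomer, with no E/Z question because the new terminus carries two methyl groups.

Step 2
Reactants: 2 tert-butyl(dimethyl)[(4-methylpenta-1,3-dien-3-yl)oxy]silane; 3 2-methoxy-6-methylcyclohexa-2,5-diene-1,4-dione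
Product: 5 (4aS,8aR)-2-methoxy-5,5,8a-trimethyl-4a,5,8,8a-tetrahydronaphthalene-1,4,6(7H)-trione (cis-fused), via silyl enol ether cycloadduct 4 (not isolated)
Conditions: 2 (1.5 equiv), (S)-BINOL/TiCl2(OiPr)2 (1:1, 20 mol%), 4 Å MS, CH2Cl2, −30 → 0 °C; then 1 M HCl, THF, rt
Reagents that add atoms: none
Why: The TiCl2(binolate) Lewis acid should chelate the C-1 carbonyl and the 2-methoxy oxygen of 3, lowering the LUMO of the methyl-bearing double bond and making its CH carbon the β-carbon, so that diene 2 adds in an endo, strongly asynchronous [4+2] cycloaddition with its nucleophilic CMe2 terminus bonding to that CH carbon (C-5 to C-4a) and its CH2 terminus to the methyl-bearing carbon (C-8 to C-8a). The closest known reaction type is the chiral BINOL/TiCl2-catalysed Diels–Alder reaction of 2-methoxy-1,4-benzoquinones with silyloxy dienes, together with Lewis-acid-promoted cycloadditions of 4,4-disubstituted 2-silyloxy dienes to 2-methylcycloalkenones. Ring A closes as a six-membered carbocycle by suprafacial [4π+2π] addition (in the stepwise limit a Mukaiyama–Michael addition followed by a 6-endo-trig Michael closure, which gives the same ring). The new stereocentres C-8a (quaternary, kept to the end) and C-4a arise cis from the suprafacial addition, and their absolute sense is set by the BINOL ligand shielding one face of the chelated quinone. The step needs site selectivity (methyl-bearing rather than methoxy-bearing double bond), regioselectivity and face selectivity; the first comes from vinylogous-ester deactivation of the methoxy alkene, the second from chelation at C-1 reinforced by the steric preference of the CMe2 terminus for the CH carbon, the third from the ligand. C-4a is corrected in step 3, so only C-8a has to be right here, and acid work-up hydrolyses the silyl enol ether to the C-6 ketone.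

Step 3
Reactants: 5 (4aS,8aR)-2-methoxy-5,5,8a-trimethyl-4a,5,8,8a-tetrahydronaphthalene-1,4,6(7H)-trione
Product: 6 (4aR,8aR)-2-methoxy-5,5,8a-trimethyl-4a,5,8,8a-tetrahydronaphthalene-1,4,6(7H)-trione (trans-fused)
Conditions: NaOMe (0.2 equiv), MeOH, 0 °C → rt
Reagents that add atoms: none
Why: Base-mediated epimerisation through the C-4 enolate should reprotonate C-4a anti to the angular methyl and give the trans-decalin, expected to be the more stable isomer; C-8a is quaternary and cannot change, and methoxide exchange at C-2 is degenerate.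

Step 4
Reactants: 6 (4aR,8aR)-2-methoxy-5,5,8a-trimethyl-4a,5,8,8a-tetrahydronaphthalene-1,4,6(7H)-trione
Product: 7 (4aR,6S,8aR)-6-hydroxy-2-methoxy-5,5,8a-trimethyl-4a,5,6,7,8,8a-hexahydronaphthalene-1,4-dione
Conditions: LiBH(s-Bu)3 (L-Selectride, 1.05 equiv), THF, −78 °C; then H2O
Reagents that add atoms: none
Why: The C-6 carbonyl is the only unconjugated ketone (C-4 is a vinylogous ester carbonyl, C-1 a cross-conjugated ketone next to a quaternary carbon), and the bulky hydride should attack it equatorially, as is usual for ketones flanked by a gem-dimethyl carbon in trans-decalins, to give the axial (6S) alcohol cis to H-4a and trans to the 8a-methyl (chemo- and diastereoselective ketone reduction).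

Step 5
Reactants: 7 (4aR,6S,8aR)-6-hydroxy-2-methoxy-5,5,8a-trimethyl-4a,5,6,7,8,8a-hexahydronaphthalene-1,4-dione
Product: 8 (4aS,6S,8aR)-6-hydroxy-2-methoxy-5,5,8a-trimethyl-1-methylidene-4a,5,6,7,8,8a-hexahydronaphthalen-4(1H)-one
Conditions: Ph3PCH3Br (3 equiv), KOtBu (3 equiv), toluene, rt → 80 °C
Reagents that add atoms: methyltriphenylphosphonium bromide, C[P+](c1ccccc1)(c1ccccc1)c1ccccc1.[Br-]
Why: Wittig methylenation should occur at C-1, the only ketone carbonyl left (the vinylogous ester carbonyl C-4 is inert to the ylide and the alcohol is carried as its alkoxide); C-1 has no α-hydrogen, so forcing conditions for a hindered ketone can be used.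

Step 6
Reactants: 8 (4aS,6S,8aR)-6-hydroxy-2-methoxy-5,5,8a-trimethyl-1-methylidene-4a,5,6,7,8,8a-hexahydronaphthalen-4(1H)-one
Product: 10 (4aS,6S,8aR)-6-hydroxy-5,5,8a-trimethyl-1-methylidene-4a,5,6,7,8,8a-hexahydronaphthalen-2(1H)-one, via allylic alcohol 9 (not isolated)
Conditions: i-Bu2AlH (DIBAL-H, 3 equiv), CH2Cl2, −78 °C; then 1 M H2SO4, THF, 0 °C
Reagents that add atoms: water, O
Why: Stork–Danheiser transposition: 1,2-reduction of the vinylogous ester carbonyl, then acid ionises the C-4 alcohol with help from the enol ether and water adds at C-2, which loses methanol to give the C-2 ketone and the C-3=C-4 double bond; the carbinol stereocentre of 9 is destroyed again.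

Step 7
Reactants: 10 (4aS,6S,8aR)-6-hydroxy-5,5,8a-trimethyl-1-methylidene-4a,5,6,7,8,8a-hexahydronaphthalen-2(1H)-one; 11 7-hydroxy-2H-chromen-2-one (umbelliferone)
Product: 12 7-{[(1R,4aS,6S,8aR)-6-hydroxy-5,5,8a-trimethyl-2-oxo-1,2,4a,5,6,7,8,8a-octahydronaphthalen-1-yl]methoxy}-2H-chromen-2-one
Conditions: 11 (1.5 equiv), Cs2CO3 (0.2 equiv), MeCN (concentrated), rt
Reagents that add atoms: none
Why: Oxa-Michael addition of the phenoxide should take place at the unhindered exocyclic methylene of the α-methylene ketone (the ring β-carbon C-4 sits next to the doubly neopentyl C-4a), and protonation of the enolate at C-1 anti to the angular methyl, also the thermodynamic outcome, places the aryloxymethyl group equatorial and cis to that methyl.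

Step 8
Reactants: 12 7-{[(1R,4aS,6S,8aR)-6-hydroxy-5,5,8a-trimethyl-2-oxo-1,2,4a,5,6,7,8,8a-octahydronaphthalen-1-yl]methoxy}-2H-chromen-2-one
Product: 13 7-{[(1R,4aS,6S,8aR)-6-hydroxy-5,5,8a-trimethyl-2-methylidene-1,2,4a,5,6,7,8,8a-octahydronaphthalen-1-yl]methoxy}-2H-chromen-2-one
Conditions: Zn/CH2Br2/TiCl4 (preformed in THF), CH2Cl2, 0 °C → rt
Reagents that add atoms: dibromomethane, BrCBr
Why: Non-basic Lombardo methylenation with the zinc/titanium gem-dimetal reagent should convert the enone carbonyl into the exocyclic methylene of the conjugated diene without enolising the epimerisable C-1 centre or eliminating the β-aryloxy group, and should leave the coumarin lactone and the free alcohol untouched.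

**Compound list**
1 | 4-methylpent-1-en-3-one | CC(C)C(=O)C=C | starting material
2 | tert-butyl(dimethyl)[(4-methylpenta-1,3-dien-3-yl)oxy]silane | C=CC(O[Si](C)(C)C(C)(C)C)=C(C)C | intermediate
3 | 2-methoxy-6-methylcyclohexa-2,5-diene-1,4-dione | COC1=CC(=O)C=C(C)C1=O | starting material
4 | (4aS,8aR)-6-{[tert-butyl(dimethyl)silyl]oxy}-2-methoxy-5,5,8a-trimethyl-4a,5,8,8a-tetrahydronaphthalene-1,4-dione (cis-fused) | COC1=CC(=O)[C@H]2C(C)(C)C(O[Si](C)(C)C(C)(C)C)=CC[C@@]2(C)C1=O | intermediate
5 | (4aS,8aR)-2-methoxy-5,5,8a-trimethyl-4a,5,8,8a-tetrahydronaphthalene-1,4,6(7H)-trione (cis-fused) | COC1=CC(=O)[C@H]2C(C)(C)C(=O)CC[C@@]2(C)C1=O | intermediate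
6 | (4aR,8aR)-2-methoxy-5,5,8a-trimethyl-4a,5,8,8a-tetrahydronaphthalene-1,4,6(7H)-trione (trans-fused) | COC1=CC(=O)[C@@H]2C(C)(C)C(=O)CC[C@@]2(C)C1=O | intermediate
7 | (4aR,6S,8aR)-6-hydroxy-2-methoxy-5,5,8a-trimethyl-4a,5,6,7,8,8a-hexahydronaphthalene-1,4-dione | COC1=CC(=O)[C@@H]2C(C)(C)[C@@H](O)CC[C@@]2(C)C1=O | intermediate
8 | (4aS,6S,8aR)-6-hydroxy-2-methoxy-5,5,8a-trimethyl-1-methylidene-4a,5,6,7,8,8a-hexahydronaphthalen-4(1H)-one | COC1=CC(=O)[C@@H]2C(C)(C)[C@@H](O)CC[C@@]2(C)C1=C | intermediate
9 | (4R,4aS,6S,8aR)-2-methoxy-5,5,8a-trimethyl-1-methylidene-1,4,4a,5,6,7,8,8a-octahydronaphthalene-4,6-diol (expected C-4 epimer; this centre is lost in the same step) | COC1=C[C@H](O)[C@@H]2C(C)(C)[C@@H](O)CC[C@@]2(C)C1=C | intermediate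
10 | (4aS,6S,8aR)-6-hydroxy-5,5,8a-trimethyl-1-methylidene-4a,5,6,7,8,8a-hexahydronaphthalen-2(1H)-one | O=C1C=C[C@@H]2C(C)(C)[C@@H](O)CC[C@@]2(C)C1=C | intermediate
11 | 7-hydroxy-2H-chromen-2-one (umbelliferone) | Oc1ccc2ccc(=O)oc2c1 | starting material
12 | 7-{[(1R,4aS,6S,8aR)-6-hydroxy-5,5,8a-trimethyl-2-oxo-1,2,4a,5,6,7,8,8a-octahydronaphthalen-1-yl]methoxy}-2H-chromen-2-one | O=C1C=C[C@@H]2C(C)(C)[C@@H](O)CC[C@@]2(C)[C@@H]1COc1ccc2ccc(=O)oc2c1 | intermediate
13 | 7-{[(1R,4aS,6S,8aR)-6-hydroxy-5,5,8a-trimethyl-2-methylidene-1,2,4a,5,6,7,8,8a-octahydronaphthalen-1-yl]methoxy}-2H-chromen-2-one | C=C1C=C[C@@H]2C(C)(C)[C@@H](O)CC[C@@]2(C)[C@@H]1COc1ccc2ccc(=O)oc2c1 | target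

Total step count: 8. Longest linear sequence: 8 steps (1 → 13; 3 and 11 are bought).

**Steps most likely to fail**

Step 2. The Z-methyl group of 2 disfavours the s-cis conformer, so the cycloaddition may be outrun by Lewis-acid cleavage of the silyl enol ether. Face selectivity under the chelating titanium catalyst may also be modest or of the opposite sense, in which case the antipodal ligand would be used. The fallback sets out from 3 and comes back to the route at 9; it turns the polarity of the cycloaddition round. A cationic boron Lewis acid, (S)-3,3-diphenyl-1-(o-tolyl)tetrahydropyrrolo[1,2-c][1,3,2]oxazaborole protonated with Tf2NH, should bind the more basic vinylogous-ester carbonyl (C-4) and catalyse the Diels–Alder reaction with commercial 4-methylpenta-1,3-diene F1. Its CH2 end is now the nucleophilic terminus and adds to the methyl-bearing β-carbon, giving the cis adduct F2 with the same two ring A bonds. Base (DBU, toluene) then gives the trans isomer F3. mCPBA epoxidises the isolated ring A alkene from the face opposite the two axial methyl groups to give the epoxide F4. Wittig methylenation at C-1 gives the methylidene epoxide F5. LiAlH4 reduces the C-4 carbonyl and opens the epoxide trans-diaxially at C-7, which leaves the axial C-6 alcohol and gives 9, ready for the acid treatment of step 6.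

Step 4. Conjugate hydride delivery to the methoxy-enedione of ring B, or attack at C-1, may compete with reduction of the ring A ketone, and equatorial attack may be incomplete. The fallback sets out from 4 and comes back at 9; ring B is made inert before the ring A ketone is set free. Step 2 is worked up without acid so that 4 is isolated, and DBU gives the trans-fused silyl enol ether F6. Wittig methylenation at C-1 gives the methylidene silyl enol ether F7. i-Bu2AlH reduces the C-4 carbonyl to the allylic alcohol F8. Bu4NF in THF cleaves the silyl enol ether to the ring A ketone F9 without touching the methyl dienol ether. LiBH(s-Bu)3, now with no carbonyl or acceptor left in ring B, gives 9.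

Step 8. Umbelliferone may be lost by β-elimination (retro-oxa-Michael) under the Lewis-acidic conditions, or methylenation of the conjugated, α-branched ketone may be slow. The fallback sets out from 10 and comes back at 13, so it also bypasses step 7; the aryl ether is made last by substitution instead of conjugate addition. Copper-catalysed conjugate borylation (B2pin2, CuCl, NaOtBu, MeOH, THF) of the exocyclic methylene gives the β-boryl ketone F10. Zn/CH2Br2/TiCl4 methylenation, with no β-leaving group present, gives the boryl diene F11. NaBO3·4H2O oxidation gives the diol F12. A Mitsunobu reaction (PPh3, DIAD, THF) with 11 etherifies the primary alcohol in the presence of the hindered axial secondary one to give 13.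

**Further compounds**
F1 | step 2 | 4-methylpenta-1,3-diene | C=CC=C(C)C
F2 | step 2 | (4aS,8aR)-2-methoxy-5,5,8a-trimethyl-4a,5,8,8a-tetrahydronaphthalene-1,4-dione (cis-fused) | COC1=CC(=O)[C@H]2C(C)(C)C=CC[C@@]2(C)C1=O
F3 | step 2 | (4aR,8aR)-2-methoxy-5,5,8a-trimethyl-4a,5,8,8a-tetrahydronaphthalene-1,4-dione (trans-fused) | COC1=CC(=O)[C@@H]2C(C)(C)C=CC[C@@]2(C)C1=O
F4 | step 2 | 6,7-epoxide of F3, oxirane oxygen on the face opposite the 8a-methyl group | COC1=CC(=O)[C@@H]2C(C)(C)[C@H]3O[C@H]3C[C@@]2(C)C1=O
F5 | step 2 | 1-methylidene analogue of F4 (C-1 carbonyl replaced by C=CH2) | COC1=CC(=O)[C@@H]2C(C)(C)[C@H]3O[C@H]3C[C@@]2(C)C1=C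
F6 | step 4 | (4aR,8aR)-6-{[tert-butyl(dimethyl)silyl]oxy}-2-methoxy-5,5,8a-trimethyl-4a,5,8,8a-tetrahydronaphthalene-1,4-dione (trans-fused) | COC1=CC(=O)[C@@H]2C(C)(C)C(O[Si](C)(C)C(C)(C)C)=CC[C@@]2(C)C1=O
F7 | step 4 | 1-methylidene analogue of F6 (C-1 carbonyl replaced by C=CH2) | COC1=CC(=O)[C@@H]2C(C)(C)C(O[Si](C)(C)C(C)(C)C)=CC[C@@]2(C)C1=C
F8 | step 4 | C-4 allylic alcohol from F7 (4R; silyl enol ether and methyl dienol ether intact) | COC1=C[C@H](O)[C@@H]2C(C)(C)C(O[Si](C)(C)C(C)(C)C)=CC[C@@]2(C)C1=C
F9 | step 4 | (4R,4aS,8aR)-4-hydroxy-2-methoxy-5,5,8a-trimethyl-1-methylidene-1,4,4a,7,8,8a-hexahydronaphthalen-6(5H)-one | COC1=C[C@H](O)[C@@H]2C(C)(C)C(=O)CC[C@@]2(C)C1=C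
F10 | step 8 | 6-hydroxy-5,5,8a-trimethyl-1-[(4,4,5,5-tetramethyl-1,3,2-dioxaborolan-2-yl)methyl]-4a,5,6,7,8,8a-hexahydronaphthalen-2(1H)-one, configuration at every stereocentre as in 12 | O=C1C=C[C@@H]2C(C)(C)[C@@H](O)CC[C@@]2(C)[C@@H]1CB1OC(C)(C)C(C)(C)O1
F11 | step 8 | 2-methylidene analogue of F10 (C-2 carbonyl replaced by C=CH2), configuration as in 13 | C=C1C=C[C@@H]2C(C)(C)[C@@H](O)CC[C@@]2(C)[C@@H]1CB1OC(C)(C)C(C)(C)O1
F12 | step 8 | [(1R,4aS,6S,8aR)-6-hydroxy-5,5,8a-trimethyl-2-methylidene-1,2,4a,5,6,7,8,8a-octahydronaphthalen-1-yl]methanol | C=C1C=C[C@@H]2C(C)(C)[C@@H](O)CC[C@@]2(C)[C@@H]1CO
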